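A one-step reaction is followed by the fraction left, and this ochre flask can be followed the same way although three steps are possible.

the same everywhere: solid substrate 0.0020 M
- ochre: enzyme 0.10 µM; the very flask that is asked about, followed so far
- blue: enzyme 0.050 µM; run made earlier
- flask: enzyme 0.10 µM; time 30 min

- ochre (time / min: solid substrate / %, target / %, side product / %): 0.833: 87, 9, 1; 2.50: 57, 28, 0; 4.00: 35, 49, 2; 6.00: 8, 71, 8; 10.0: 1, 87, 14; 12.0: 0, 87, 14; 15.0: 0, 85, 15
- blue (time / min: solid substrate / %, target / %, side product / %): 1.00: 83, 4, 1; 3.00: 57, 24, 3; 6.00: 15, 56, 12; 10.0: 0, 73, 22; 12.0: 0, 74, 25; 15.0: 0, 78, 22; 20.0: 2, 77, 24

(readings scatter by 1.5 percentage points)

- in percentages every species weighs as the solid substrate in it: one side product counts as two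
- as a solid, counted per litre of solution: solid substrate
- the numbers in the tables scatter by 1.5 percentage points (one standard deviation)
- steps thought possible: solid substrate <-> starting material; starting material + enzyme -> target + enzyme; starting material + target -> side product
- at the start none of the solid substrate is in solution
- what has only dissolved of solid substrate counts as not reacted
- the reaction counts as stopped when no species that holds the solid substrate changes by six tenths of a point or more over the second half of the time

1. at 30 min, what has stopped the reaction, if anything has (for what has run out or reacted, a solid counts together with what of it has only dissolved) (all of the solid substrate has reacted / it is still moving)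
2. part of the solid substrate that has turned into other species by 30 min (what has only dissolved does not count)
3. the target standing at 30 min, as a percentage of the solid substrate charged
4. the side product standing at 30 min, as a percentage of the solid substrate charged

1. In the flask, c(solid substrate) = 0.0020 M was charged. The solid dissolves to starting material, the enzyme turns that into target, and starting material with target gives side product.

2. The open part is what of the charge is neither target nor side product, so it is solid substrate plus starting material. The last three ochre readings, from 10.0 min to 15.0 min, give a mean open part of −0.667%, smaller in size than the scatter of 1.5 percentage points.

3. Each step thought possible that takes target also takes starting material, so with the open part at zero the pair stays as it stands. In the blue run, with 0.050 µM of enzyme, target and side product read 100% together at 15.0 min, and its target reads 78% there and 77% at 20.0 min.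

4. My own reckoning for 30 min is the mean of the last three ochre readings: target 86.3%, side product 14.3%.

5. Leave the flask as it stands until 30 min and add no solid substrate, since this reckoning is for the present charge.

The forecast gives all of the solid substrate has reacted, conversion 100%, target 86% and side product 14%, holding that “nothing should change up to 30 min”.

The flask gives all of the solid substrate has reacted, conversion 100%, target 85.4% and side product 14.6%.

    solid substrate ⇌ starting material, rate k1*(cs1 - [starting material]) while solid is left; crystals form when [starting material] > cs1 (solubility = 1.20 mM, k = 0.00510 /s)
    starting material + enzyme → target + enzyme, rate k2*[starting material]*[enzyme]/(1 + ([starting material]/Km2) + ([target]/Kp2)) (4.20 mM, 2.90 mM, k = 2.90 × 10⁵ /M/s)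
    starting material + target → side product (k = 1.80 /M/s)

At 3.16 min in this flask, starting material is turned into target 16 times faster than it is taken with target into side product, a selectivity factor for that moment, and the side-product step has >99.9% of its turnover up to 30 min behind it at 15.0 min, where the open part, read as −0.667% from the last ochre readings, holds starting material 0% and solid substrate 0%. The neighbour flask with c(solid substrate) = 0.0034 M also ends with an open part of 0% at 30 min, holding target 75.4% and side product 24.6%.

The data are simulated with constants of no real substance; noise was put on by code.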